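Amounts first: I divided each run's first reading, as a share of the substrate, by its time and its charged partner concentration. South gave 0.386 M⁻¹ min⁻¹, south-east 0.350 M⁻¹ min⁻¹ and east 0.373 M⁻¹ min⁻¹. East read 16.8% against south's 16.2%, with 15.0 mM of partner charged against 14.0 mM, so at the first reading the share went with the charged partner concentration, as a second-order step of substrate with partner has it at the start. I took the mean, 0.370 M⁻¹ min⁻¹.

| flask | substrate | partner | remark | time |
|---|---|---|---|---|
| south | 10 mM | 1.4 equiv | run made earlier |  |
| south-east | 10 mM | 2.2 equiv | run made earlier |  |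
| east | 15 mM | 1 equiv | run made earlier |  |
| flask | 10 mM | 1.00 equiv |  | 6.0 h |

| run | time / h | first product / % |
|---|---|---|
| south | 0.500 | 16.2 |
| south | 0.833 | 21.5 |
| south | 1.33 | 25.9 |
| south | 2.00 | 30.1 |
| south | 3.00 | 34.3 |
| south | 5.00 | 40.7 |
| south | 8.00 | 46.6 |
| south-east | 0.500 | 23.1 |
| south-east | 0.833 | 28.0 |
| south-east | 1.33 | 32.2 |
| south-east | 2.00 | 36.0 |
| south-east | 3.00 | 39.4 |
| south-east | 5.00 | 45.1 |
| south-east | 8.00 | 49.1 |
| east | 0.500 | 16.8 |
| east | 1.00 | 22.2 |
| east | 2.00 | 28.8 |
| east | 4.00 | 35.8 |
| east | 8.00 | 43.6 |

(scatter of a reading: 0.3 percentage points)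

- the earlier runs were read with a standard deviation of 0.3 percentage points

- equivalents of partner to substrate, everything else as given, that leave most first product at 6.0 h
- the amount of first product then, in percent of the substrate charged
- the amount of first product with the amounts as given

The ladder, fastest rung first, uses the inverse of that mean times the partner concentration. South-east took 2.05 h, south 3.22 h and the flask 4.51 h. On these rungs the first product climbed steeply. South's last stretch gained 1.97 % h⁻¹, a creep with an inverse of 50.8 h. The flask's 6.0 h lay past its rung, so I expected it on the creep.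

Mean times partner concentration times time gave 1.33 for the flask: this is the partner clock. East, also at 1 equiv, reached the same clock at 4.00 h, so I committed to its reading, 35.8%, for n.

The forecast said “the partner mainly sets the clock” and gave 36.5%, a little above mine, with 51% at 5 equiv.

The flask gave 36.7%, and the best charge was 2.19 equiv, with 46.5%, below the forecast's charge.

    partner + first product ⇌ bis adduct (K = 29.0 M⁻¹, k = 0.391 M⁻¹ min⁻¹)
    first product ⇌ isomer of the product (K = 0.625, k = 0.0205 min⁻¹)
    substrate ⇌ dormant form (K = 0.440, k = 0.00510 min⁻¹)
    substrate + partner → first product (k = 0.696 M⁻¹ min⁻¹)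

At clock 1.33 the flask still held 24.6% substrate. The best charge read 2.91 on the clock and left 5.71% substrate with 15.1% bis adduct. The neighbour at 4.00 equiv read 5.32; there substrate stood at 0.822%, first product at 40.9% and bis adduct at 31.7%.

(The data come from a simulation with made-up constants; scatter was added.)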